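**Retrosynthetic overview**
1. The target is (5S,6S,7S,10S)-6-acetoxy-7-(3-methylbutanoyloxy)labda-8,13E-dien-15-oic acid. Both esters are installed last from a 7α-hydroxy-6-ketone, and the side chain is attached at C9 by an sp2–sp3 Negishi coupling of a C8=C9 enol triflate.
2. Ring B is made first, from 4-methoxy-2,6-dimethylphenol, as the ene-dione aldehyde 7; its C10 quaternary centre is set by a Pd-catalysed asymmetric allylation. Ring A is made second, in the key step.
3. Key disconnection: ring A = aldehyde 7 + 2-methylpropene. C2–C3 forms by Prins addition and C4–C5 by capture of the resulting tertiary cation, in one flask (a formal [4+2] annulation).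
4. Enabling feature: in ring B the C6 carbonyl can enolise only towards C5 (C7 is sp2, C10 is quaternary), and C10 carries the C1H2–C2H=O arm. Electrophilic C2 and nucleophilic C5 therefore form a 1,4-dipole that spans exactly the C3H2=C4(CH3)2 unit; the same ene-dione later gives the C9 enolate regiospecifically.

Key step: step 5

Remark: labdane numbering is used for atoms throughout (C1–C10 decalin, C11–C15 side chain); compounds 9, 10 and 11 are mixtures of epimers at C2, a centre that step 6 removes.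
Remark (assumption): (R)-t-Bu-PHOX is assumed to give the (S) centre in step 3, by analogy with the sense of induction known for 2-methylcyclohexanone enol carbonates; if the sense is opposite, the (S) ligand is used.

**Route**

Step 1
Reactants: 1 4-methoxy-2,6-dimethylphenol
Product: 2 quinone monoketal 4,4-dimethoxy-2,6-dimethylcyclohexa-2,5-dien-1-one
Conditions: PhI(OAc)2 (1.1 equiv), MeOH, 0 °C
Reagents that add atoms: methanol, CO
Why: Oxidative dearomatisation of a para-alkoxyphenol, in which the aryl-iodine reagent oxidises the phenol and methanol adds at C4 to give the quinone monoketal; no stereocentre is formed.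

Step 2
Reactants: 2 quinone monoketal
Product: 4 allyl 4,4-dimethoxy-2,6-dimethylcyclohexa-1,5-dien-1-yl carbonate, via lithium dienolate 3 (not isolated)
Conditions: LiBH(s-Bu)3 (1.05 equiv), THF, −78 °C; then ClCO2CH2CH=CH2, −78 → 0 °C
Reagents that add atoms: allyl chloroformate, C=CCOC(=O)Cl
Why: Conjugate reduction followed by enolate O-acylation: hydride adds to one of the two symmetry-equivalent unsubstituted β-carbons, which also stops a second reduction, and the hindered tetrasubstituted enolate is acylated on oxygen.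

Step 3
Reactants: 4 allyl enol carbonate
Product: 6 (6S)-2,6-dimethyl-6-(prop-2-en-1-yl)cyclohex-2-ene-1,4-dione, via allylated dimethyl ketal 5 (not isolated)
Conditions: Pd2(dba)3 (2.5 mol %), (R)-t-Bu-PHOX (6 mol %), THF, 25 °C; then 1 M HCl, THF, 25 °C
Reagents that add atoms: water, O
Why: Pd-catalysed decarboxylative asymmetric allylic alkylation (Tsuji–Trost type, enol carbonate variant), in which loss of CO2 gives a chiral Pd–PHOX enolate/π-allyl pair that allylates one face of C10 and sets the quaternary centre; aqueous acid then unmasks the C6 ketone.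

Step 4
Reactants: 6 allyl ene-dione
Product: 7 aldehyde 2-[(1S)-1,3-dimethyl-2,5-dioxocyclohex-3-en-1-yl]acetaldehyde
Conditions: OsO4 (2 mol %), NaIO4 (4 equiv), 2,6-lutidine, dioxane/H2O, 25 °C
Reagents that add atoms: sodium periodate, [Na+].[O-]I(=O)(=O)=O
Why: Lemieux–Johnson cleavage, in which OsO4 dihydroxylates the electron-rich terminal alkene in preference to the electron-poor ene-dione C=C and periodate cleaves the diol, leaving C1–C2 as CH2–CHO.

Step 5
Reactants: 7 aldehyde; 8 2-methylpropene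
Product: 10 cis-fused hydroxy ene-dione (4aR,8aS)-7-hydroxy-2,5,5,8a-tetramethyl-4a,5,6,7,8,8a-hexahydronaphthalene-1,4-dione (both carbinol epimers), via chlorotitanium alkoxide 9 (not isolated)
Conditions: 8 (10 equiv), TiCl4 (3 equiv), CH2Cl2, −78 °C; excess 8 purged (N2, −50 °C); −50 → 0 °C; H2O
Reagents that add atoms: none
Why: Proposed new method: the TiCl4-activated aldehyde carbon C2 is attacked by the CH2 terminus of 8 (Prins addition, C2–C3 bond) and the tertiary C4 cation collapses to the C4 chloride 9 at −78 °C; after excess 8 is removed and the mixture warmed, TiCl4 re-ionises C4–Cl while the TiCl4-bound C6 ketone enolises towards C5, and the enol carbon captures the cation (C4–C5 bond). The closest known reaction types are Lewis-acid Prins and carbonyl-ene additions of aldehydes to 1,1-disubstituted alkenes, Prins/Friedel–Crafts [4+2] annulations, and TiCl4-mediated α-tert-alkylation of enol derivatives by tertiary chlorides. Ring A closes as a six-membered ring in the 6-(enolexo) mode onto a planar tertiary carbenium ion, the C5=C6 enol bond staying exocyclic to the new ring. C5 is the only new ring-fusion centre: the C1 tether can reach only its own face of the flat dienol, so the cis-fused isomer is expected and is inverted in step 7, while the C2 carbinol forms unselectively and is removed in step 6 and C10 is untouched. The step needs the aldehyde rather than the two hindered, conjugated ketones to act as the Prins electrophile, enolisation at C5 only (C7 is sp2, C10 quaternary, the C9 ketone has no α-hydrogen), and C- rather than O-alkylation (O-attack would need an eight-membered ring). Chloride capture at low temperature and removal of excess 8 before re-ionisation are what keep the cation from oligomerising the alkene.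

Step 6
Reactants: 10 cis-fused hydroxy ene-dione
Product: 12 cis-fused ene-dione (4aR,8aS)-2,5,5,8a-tetramethyl-4a,5,6,7,8,8a-hexahydronaphthalene-1,4-dione, via thiocarbonylimidazolide 11 (not isolated)
Conditions: 1,1′-thiocarbonyldiimidazole, DMAP (cat.), ClCH2CH2Cl, 70 °C; then Bu3SnH, AIBN (cat.), toluene, 90 °C
Reagents that add atoms: none
Why: Barton–McCombie deoxygenation removes the C2 hydroxyl left by the aldehyde activating group; the C=S group should trap Bu3Sn radicals much faster than the ene-dione, and the secondary C2 radical is reduced by Bu3SnH.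

Step 7
Reactants: 12 cis-fused ene-dione
Product: 14 trans-fused ene-dione (4aS,8aS)-2,5,5,8a-tetramethyl-4a,5,6,7,8,8a-hexahydronaphthalene-1,4-dione, via lithium dienolate 13 (not isolated)
Conditions: LiN(SiMe3)2 (1.1 equiv), THF, −78 → −20 °C; then AcOH, THF, −78 °C
Reagents that add atoms: none
Why: Kinetic protonation of an enolate: C5–H is the only α-hydrogen of either ketone, and the planar C5 enolate should be protonated axially from the α-face, anti to the syn-axial C10 and C4β methyl groups, which converts the cis into the trans ring fusion (5α-H).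

Step 8
Reactants: 14 trans-fused ene-dione
Product: 16 enol triflate (4aS,8aS)-2,5,5,8a-tetramethyl-4-oxo-3,4,4a,5,6,7,8,8a-octahydronaphthalen-1-yl trifluoromethanesulfonate, via lithium enolate 15 (not isolated)
Conditions: LiBH(s-Bu)3 (1.1 equiv), THF, −78 °C; then N-(5-chloropyridin-2-yl)triflimide, −78 → 0 °C
Reagents that add atoms: N-(5-chloropyridin-2-yl)-N-[(trifluoromethyl)sulfonyl]trifluoromethanesulfonamide, O=S(=O)(N(c1ccc(Cl)cn1)S(=O)(=O)C(F)(F)F)C(F)(F)F
Why: Conjugate reduction with enolate trapping: the bulky hydride should add to unsubstituted C7 (β to the C9 carbonyl) rather than to methyl-bearing C8, so the C9 enolate forms regiospecifically and O-triflation fixes the tetrasubstituted C8=C9 bond; no stereocentre is formed.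

Step 9
Reactants: 17 tert-butyl(but-3-yn-1-yloxy)dimethylsilane
Product: 19 2-(trimethylsilyl)ethyl (2E)-5-{[tert-butyl(dimethyl)silyl]oxy}-3-methylpent-2-enoate, via alkenylalane 18 (not isolated)
Conditions: Me3Al (2 equiv), Cp2ZrCl2 (0.2 equiv), CH2Cl2, 0 → 25 °C; then ClCO2CH2CH2SiMe3, 0 → 25 °C
Reagents that add atoms: trimethylaluminium, C[Al](C)C; 2-(trimethylsilyl)ethyl chloroformate, C[Si](C)(C)CCOC(=O)Cl
Why: Zr-catalysed carboalumination of a terminal alkyne (Negishi carbometalation) adds Me and Al syn with Me on the internal carbon, and acylation of the alkenyl–Al bond with retention gives the (E)-trisubstituted enoate.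

Step 10
Reactants: 19 silyl ether enoate
Product: 20 2-(trimethylsilyl)ethyl (2E)-5-bromo-3-methylpent-2-enoate
Conditions: Ph3PBr2 (1.3 equiv), CH2Cl2, 0 → 25 °C
Reagents that add atoms: dibromotriphenylphosphorane, BrP(Br)(c1ccccc1)(c1ccccc1)c1ccccc1
Why: Appel-type direct conversion of a primary silyl ether into the bromide, in which the phosphonium reagent activates the ether oxygen and bromide displaces at the primary carbon; the alkene geometry is not involved.

Step 11
Reactants: 16 enol triflate; 20 bromide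
Product: 22 2-(trimethylsilyl)ethyl (2E)-3-methyl-5-[(4aS,8aS)-2,5,5,8a-tetramethyl-4-oxo-3,4,4a,5,6,7,8,8a-octahydronaphthalen-1-yl]pent-2-enoate, via alkylzinc bromide 21 (not isolated)
Conditions: 20, Zn dust, I2 (cat.), DMA, 70 °C; then 16, PdCl2(dppf) (5 mol %), THF, 50 °C
Reagents that add atoms: none
Why: Negishi sp3–sp2 cross-coupling: zinc insertion into the primary bromide tolerates the enoate, and Pd-catalysed coupling with the alkenyl triflate joins C11 to C9 with retention of both alkene geometries.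

Step 12
Reactants: 22 β,γ-unsaturated ketone
Product: 24 2-(trimethylsilyl)ethyl (2E)-5-[(3S,4aS,8aS)-3-hydroxy-2,5,5,8a-tetramethyl-4-oxo-3,4,4a,5,6,7,8,8a-octahydronaphthalen-1-yl]-3-methylpent-2-enoate, via sodium dienolate 23 (not isolated)
Conditions: NaN(SiMe3)2 (1.1 equiv), THF, −78 °C; then 2-(phenylsulfonyl)-3-phenyloxaziridine, −78 °C; AcOH quench
Reagents that add atoms: 2-(phenylsulfonyl)-3-phenyloxaziridine, O=S(=O)(N1OC1c1ccccc1)c1ccccc1
Why: Davis enolate oxidation: the kinetic enolate forms at doubly activated C7 (α to the C6 carbonyl and allylic), and the oxaziridine should attack the α-carbon C7 of the dienolate axially from the α-face, anti to the C10 methyl group, giving the 7α-alcohol with the C8=C9 bond left in place.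

Step 13
Reactants: 24 7α-hydroxy ketone
Product: 25 2-(trimethylsilyl)ethyl (2E)-3-methyl-5-{(3S,4aS,8aS)-2,5,5,8a-tetramethyl-3-[(3-methylbutanoyl)oxy]-4-oxo-3,4,4a,5,6,7,8,8a-octahydronaphthalen-1-yl}pent-2-enoate
Conditions: 3-methylbutanoic anhydride (2 equiv), DMAP (0.2 equiv), pyridine, CH2Cl2, 0 → 25 °C
Reagents that add atoms: 3-methylbutanoic anhydride, CC(C)CC(=O)OC(=O)CC(C)C
Why: DMAP-catalysed acylation of the only free hydroxyl, under conditions mild enough that the C7 centre should not epimerise.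

Step 14
Reactants: 25 7α-acyloxy ketone
Product: 26 2-(trimethylsilyl)ethyl (2E)-5-{(3S,4S,4aS,8aS)-4-hydroxy-2,5,5,8a-tetramethyl-3-[(3-methylbutanoyl)oxy]-3,4,4a,5,6,7,8,8a-octahydronaphthalen-1-yl}-3-methylpent-2-enoate
Conditions: NaBH4, MeOH/THF, −20 °C
Reagents that add atoms: none
Why: Hydride reduction of a ketone whose β-face is blocked by the syn-axial C10 and C4β methyl groups, so hydride should enter from the α-face and give the axial 6β-alcohol; the trans-diaxial relation to the 7α-ester excludes acyl migration.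

Step 15
Reactants: 26 6β-alcohol
Product: 27 2-(trimethylsilyl)ethyl (2E)-5-{(3S,4S,4aS,8aS)-4-acetoxy-2,5,5,8a-tetramethyl-3-[(3-methylbutanoyl)oxy]-3,4,4a,5,6,7,8,8a-octahydronaphthalen-1-yl}-3-methylpent-2-enoate
Conditions: Ac2O, DMAP (1 equiv), pyridine, 40 °C
Reagents that add atoms: acetic anhydride, CC(=O)OC(C)=O
Why: DMAP-promoted acetylation of the hindered axial 6β-alcohol with retention at C6.

Step 16
Reactants: 27 fully acylated silylethyl ester
Product: 28 target (5S,6S,7S,10S)-6-acetoxy-7-[(3-methylbutanoyl)oxy]labda-8,13E-dien-15-oic acid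
Conditions: Bu4NF (1.5 equiv), THF, 0 °C; AcOH quench
Reagents that add atoms: none
Why: Fluoride-induced β-elimination of the 2-(trimethylsilyl)ethyl ester frees the acid under conditions that should leave the acetate and the allylic 3-methylbutanoate intact.

**Compound list**
1 | 4-methoxy-2,6-dimethylphenol | COc1cc(C)c(O)c(C)c1 | starting material
2 | 4,4-dimethoxy-2,6-dimethylcyclohexa-2,5-dien-1-one | COC1(OC)C=C(C)C(=O)C(C)=C1 | intermediate
3 | lithium 4,4-dimethoxy-2,6-dimethylcyclohexa-1,5-dien-1-olate | [Li]OC1=C(C)CC(OC)(OC)C=C1C | intermediate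
4 | allyl 4,4-dimethoxy-2,6-dimethylcyclohexa-1,5-dien-1-yl carbonate | C=CCOC(=O)OC1=C(C)CC(OC)(OC)C=C1C | intermediate
5 | (6S)-4,4-dimethoxy-2,6-dimethyl-6-(prop-2-en-1-yl)cyclohex-2-en-1-one | C=CC[C@@]1(C)CC(OC)(OC)C=C(C)C1=O | intermediate
6 | (6S)-2,6-dimethyl-6-(prop-2-en-1-yl)cyclohex-2-ene-1,4-dione | C=CC[C@@]1(C)CC(=O)C=C(C)C1=O | intermediate
7 | 2-[(1S)-1,3-dimethyl-2,5-dioxocyclohex-3-en-1-yl]acetaldehyde | O=CC[C@@]1(C)CC(=O)C=C(C)C1=O | intermediate
8 | 2-methylpropene | C=C(C)C | starting material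
9 | trichlorotitanium alkoxide of (6S)-6-(4-chloro-2-hydroxy-4-methylpentyl)-2,6-dimethylcyclohex-2-ene-1,4-dione (both carbinol epimers) | CC(C)(Cl)CC(O[Ti](Cl)(Cl)Cl)C[C@@]1(C)CC(=O)C=C(C)C1=O | intermediate
10 | (4aR,8aS)-7-hydroxy-2,5,5,8a-tetramethyl-4a,5,6,7,8,8a-hexahydronaphthalene-1,4-dione (cis-fused, both carbinol epimers) | O=C1C=C(C)C(=O)[C@@]2(C)CC(O)CC(C)(C)[C@@H]12 | intermediate
11 | O-[(4aR,8aS)-4,4,7,8a-tetramethyl-5,8-dioxo-1,2,3,4,4a,5,8,8a-octahydronaphthalen-2-yl] 1H-imidazole-1-carbothioate (both epimers at the oxygen-bearing carbon) | O=C1C=C(C)C(=O)[C@@]2(C)CC(OC(=S)n3ccnc3)CC(C)(C)[C@@H]12 | intermediate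
12 | (4aR,8aS)-2,5,5,8a-tetramethyl-4a,5,6,7,8,8a-hexahydronaphthalene-1,4-dione (cis-fused) | O=C1C=C(C)C(=O)[C@@]2(C)CCCC(C)(C)[C@@H]12 | intermediate
13 | lithium (8aS)-2,5,5,8a-tetramethyl-1-oxo-1,5,6,7,8,8a-hexahydronaphthalen-4-olate | CC1=CC(O[Li])=C2C(C)(C)CCC[C@]2(C)C1=O | intermediate
14 | (4aS,8aS)-2,5,5,8a-tetramethyl-4a,5,6,7,8,8a-hexahydronaphthalene-1,4-dione (trans-fused) | O=C1C=C(C)C(=O)[C@@]2(C)CCCC(C)(C)[C@H]12 | intermediate
15 | lithium (4aS,8aS)-2,5,5,8a-tetramethyl-4-oxo-3,4,4a,5,6,7,8,8a-octahydronaphthalen-1-olate | O=C1CC(C)=C(O[Li])[C@@]2(C)CCCC(C)(C)[C@H]12 | intermediate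
16 | (4aS,8aS)-2,5,5,8a-tetramethyl-4-oxo-3,4,4a,5,6,7,8,8a-octahydronaphthalen-1-yl trifluoromethanesulfonate | O=C1CC(C)=C(OS(=O)(=O)C(F)(F)F)[C@@]2(C)CCCC(C)(C)[C@H]12 | intermediate
17 | tert-butyl(but-3-yn-1-yloxy)dimethylsilane | C#CCCO[Si](C)(C)C(C)(C)C | starting material
18 | [(1E)-4-{[tert-butyl(dimethyl)silyl]oxy}-2-methylbut-1-en-1-yl](dimethyl)alumane | C/C(CCO[Si](C)(C)C(C)(C)C)=C\[Al](C)C | intermediate
19 | 2-(trimethylsilyl)ethyl (2E)-5-{[tert-butyl(dimethyl)silyl]oxy}-3-methylpent-2-enoate | C/C(CCO[Si](C)(C)C(C)(C)C)=C\C(=O)OCC[Si](C)(C)C | intermediate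
20 | 2-(trimethylsilyl)ethyl (2E)-5-bromo-3-methylpent-2-enoate | C/C(CCBr)=C\C(=O)OCC[Si](C)(C)C | intermediate
21 | bromo{(3E)-3-methyl-5-oxo-5-[2-(trimethylsilyl)ethoxy]pent-3-en-1-yl}zinc | C/C(CC[Zn]Br)=C\C(=O)OCC[Si](C)(C)C | intermediate
22 | 2-(trimethylsilyl)ethyl (2E)-3-methyl-5-[(4aS,8aS)-2,5,5,8a-tetramethyl-4-oxo-3,4,4a,5,6,7,8,8a-octahydronaphthalen-1-yl]pent-2-enoate | O=C1CC(C)=C(CC/C(C)=C/C(=O)OCC[Si](C)(C)C)[C@@]2(C)CCCC(C)(C)[C@H]12 | intermediate
23 | sodium dienolate of 22 (O–C6=C7–C8=C9) | [Na]OC1=CC(C)=C(CC/C(C)=C/C(=O)OCC[Si](C)(C)C)[C@@]2(C)CCCC(C)(C)[C@H]12 | intermediate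
24 | 2-(trimethylsilyl)ethyl (2E)-5-[(3S,4aS,8aS)-3-hydroxy-2,5,5,8a-tetramethyl-4-oxo-3,4,4a,5,6,7,8,8a-octahydronaphthalen-1-yl]-3-methylpent-2-enoate | O=C1[C@@H](O)C(C)=C(CC/C(C)=C/C(=O)OCC[Si](C)(C)C)[C@@]2(C)CCCC(C)(C)[C@H]12 | intermediate
25 | 2-(trimethylsilyl)ethyl (2E)-3-methyl-5-{(3S,4aS,8aS)-2,5,5,8a-tetramethyl-3-[(3-methylbutanoyl)oxy]-4-oxo-3,4,4a,5,6,7,8,8a-octahydronaphthalen-1-yl}pent-2-enoate | O=C1[C@@H](OC(=O)CC(C)C)C(C)=C(CC/C(C)=C/C(=O)OCC[Si](C)(C)C)[C@@]2(C)CCCC(C)(C)[C@H]12 | intermediate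
26 | 2-(trimethylsilyl)ethyl (2E)-5-{(3S,4S,4aS,8aS)-4-hydroxy-2,5,5,8a-tetramethyl-3-[(3-methylbutanoyl)oxy]-3,4,4a,5,6,7,8,8a-octahydronaphthalen-1-yl}-3-methylpent-2-enoate | O[C@@H]1[C@@H](OC(=O)CC(C)C)C(C)=C(CC/C(C)=C/C(=O)OCC[Si](C)(C)C)[C@@]2(C)CCCC(C)(C)[C@H]12 | intermediate
27 | 2-(trimethylsilyl)ethyl (2E)-5-{(3S,4S,4aS,8aS)-4-acetoxy-2,5,5,8a-tetramethyl-3-[(3-methylbutanoyl)oxy]-3,4,4a,5,6,7,8,8a-octahydronaphthalen-1-yl}-3-methylpent-2-enoate | CC(=O)O[C@@H]1[C@@H](OC(=O)CC(C)C)C(C)=C(CC/C(C)=C/C(=O)OCC[Si](C)(C)C)[C@@]2(C)CCCC(C)(C)[C@H]12 | intermediate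
28 | (5S,6S,7S,10S)-6-acetoxy-7-[(3-methylbutanoyl)oxy]labda-8,13E-dien-15-oic acid | CC(=O)O[C@@H]1[C@@H](OC(=O)CC(C)C)C(C)=C(CC/C(C)=C/C(=O)O)[C@@]2(C)CCCC(C)(C)[C@H]12 | target

**Step count and risks**

Total step count: 16. Longest linear sequence: 14 (steps 1–8 and 11–16); steps 9–10 make the side-chain fragment.

Step 5 (proposed method). The TiCl4-bound ketone may enolise too slowly, so that the tertiary chloride loses HCl instead of alkylating C5; the alkene may oligomerise; or the acid may induce an aromatising 1,2-shift of a C10 substituent. The fallback makes the two bonds one at a time with known reactions, setting out from 7 and returning at 10. A Me2AlCl-promoted carbonyl-ene reaction of 7 with 8 (CH2Cl2, −78 °C) should give the homoallylic alcohol (6S)-6-(2-hydroxy-4-methylpent-4-en-1-yl)-2,6-dimethylcyclohex-2-ene-1,4-dione F1. Markovnikov addition of HCl (CH2Cl2, 0 °C) gives the tertiary chloride (6S)-6-(4-chloro-2-hydroxy-4-methylpentyl)-2,6-dimethylcyclohex-2-ene-1,4-dione F2. TMSOTf/Et3N silylates the carbinol and converts the C6 ketone regiospecifically into its C5=C6 enol silane, giving (6S)-6-{4-chloro-4-methyl-2-[(trimethylsilyl)oxy]pentyl}-2,6-dimethyl-4-[(trimethylsilyl)oxy]cyclohexa-2,4-dien-1-one F3. TiCl4 (CH2Cl2, −78 → −40 °C) then effects the intramolecular α-tert-alkylation of the enol silane, and acidic work-up frees the carbinol to give 10.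

Step 7. The amide base may remove a proton from the C8 methyl group (the vinylogous position) instead of hindered C5, or proton return may not be face-selective, so that cis-fused material persists. The fallback sets out from 12 and returns at 16, replacing kinetic protonation by thermodynamic control at a later stage. The cis-fused 12 is taken unchanged through the step 8 conditions to the cis-fused triflate (4aR,8aS)-2,5,5,8a-tetramethyl-4-oxo-3,4,4a,5,6,7,8,8a-octahydronaphthalen-1-yl trifluoromethanesulfonate F4, in which ring B is no longer flat and C7 is sp3. Equilibration through the C5 enol with DBU (toluene, 80 °C) should then favour the trans-fused 16.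

Step 11. Oxidative addition and transmetalation may be slow at the tetrasubstituted triflate next to quaternary C10, so that protodezincation or reduction of the triflate wins. The fallback sets out from 16 and returns at 22, moving the sp2–sp3 coupling to the C12–C13 bond. Stille coupling of 16 with tributyl(vinyl)stannane (Pd(PPh3)4, LiCl, THF, 65 °C) should give the diene (4aS,8aS)-4-ethenyl-3,4a,8,8-tetramethyl-4a,5,6,7,8,8a-hexahydronaphthalen-1(2H)-one F5. 9-BBN-H adds to its terminal vinyl carbon to give the B-alkyl borane (4aS,8aS)-4-[2-(9-borabicyclo[3.3.1]nonan-9-yl)ethyl]-3,4a,8,8-tetramethyl-4a,5,6,7,8,8a-hexahydronaphthalen-1(2H)-one F6. The coupling partner starts from 2-(trimethylsilyl)ethyl 3-oxobutanoate F7, made from 2,2,6-trimethyl-4H-1,3-dioxin-4-one and 2-(trimethylsilyl)ethanol (xylene, 130 °C). Treatment of F7 with Tf2O and aqueous Me4NOH gives the enol triflate 2-(trimethylsilyl)ethyl (2E)-3-{[(trifluoromethyl)sulfonyl]oxy}but-2-enoate F8. B-alkyl Suzuki–Miyaura coupling of F6 with F8 (PdCl2(dppf), K3PO4, DMF/H2O, 25 °C) gives 22.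

**Further compounds**
F1 | step 5 | (6S)-6-(2-hydroxy-4-methylpent-4-en-1-yl)-2,6-dimethylcyclohex-2-ene-1,4-dione | C=C(C)CC(O)C[C@@]1(C)CC(=O)C=C(C)C1=O
F2 | step 5 | (6S)-6-(4-chloro-2-hydroxy-4-methylpentyl)-2,6-dimethylcyclohex-2-ene-1,4-dione | CC(C)(Cl)CC(O)C[C@@]1(C)CC(=O)C=C(C)C1=O
F3 | step 5 | (6S)-6-{4-chloro-4-methyl-2-[(trimethylsilyl)oxy]pentyl}-2,6-dimethyl-4-[(trimethylsilyl)oxy]cyclohexa-2,4-dien-1-one | CC(C)(Cl)CC(O[Si](C)(C)C)C[C@@]1(C)C=C(O[Si](C)(C)C)C=C(C)C1=O
F4 | step 7 | (4aR,8aS)-2,5,5,8a-tetramethyl-4-oxo-3,4,4a,5,6,7,8,8a-octahydronaphthalen-1-yl trifluoromethanesulfonate | O=C1CC(C)=C(OS(=O)(=O)C(F)(F)F)[C@@]2(C)CCCC(C)(C)[C@@H]12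
F5 | step 11 | (4aS,8aS)-4-ethenyl-3,4a,8,8-tetramethyl-4a,5,6,7,8,8a-hexahydronaphthalen-1(2H)-one | O=C1CC(C)=C(C=C)[C@@]2(C)CCCC(C)(C)[C@H]12
F6 | step 11 | (4aS,8aS)-4-[2-(9-borabicyclo[3.3.1]nonan-9-yl)ethyl]-3,4a,8,8-tetramethyl-4a,5,6,7,8,8a-hexahydronaphthalen-1(2H)-one | O=C1CC(C)=C(CCB3C4CCCC3CCC4)[C@@]2(C)CCCC(C)(C)[C@H]12
F7 | step 11 | 2-(trimethylsilyl)ethyl 3-oxobutanoate | CC(=O)CC(=O)OCC[Si](C)(C)C
F8 | step 11 | 2-(trimethylsilyl)ethyl (2E)-3-{[(trifluoromethyl)sulfonyl]oxy}but-2-enoate | C/C(OS(=O)(=O)C(F)(F)F)=C\C(=O)OCC[Si](C)(C)C
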